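The ten-membered carbocycle is traced back to a carvone-derived cyclohexene made of C1–C6 (germacrane numbering), whose C1–C6 bond is sacrificed. The plan exploits the 1,5-relationship between the C6 lactone oxygen and the C1–C10 epoxide (a masked E-olefin), and also the ring-cis C4=C5 bond. One anionic oxy-Cope shift forms C8–C9, cleaves C1–C6 and delivers the ten-membered ring, the E-C1=C10 olefin, the C6 ketone and the C8 and C7 stereocentres. Its precursor is a C6 tertiary carbinol bearing an isopropenyl group at C1 and a 4,5-dihydro-1,3-dioxepin-6-yl group, in which an aryl acetal ties O8 to O12.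

Key step: step 10

Remark: germacrane numbering (C1/C10 epoxide carbons, C3 carbinol, C4 formyl-bearing carbon, C6 lactone O–CH, C7 ring fusion, C8 ester carbinol, C11–C13 lactone carbons, C14 and C15 the carbons on C10 and C4) is used in the discussion from compound 6 on. The acetal carbon of 10–19 is carried as both epimers (left undefined in the SMILES) because step 11 erases it.

Step 1
Reactants: 1 (R)-(−)-carvone
Product: 2 cis-carveol [(1R,5R)-2-methyl-5-(prop-1-en-2-yl)cyclohex-2-en-1-ol]
Conditions: NaBH4, CeCl3·7H2O, MeOH, 0 °C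
Reagents that add atoms: none
Why: The Luche reduction gives clean 1,2-reduction of the enone, and axial hydride delivery to the half-chair with an equatorial isopropenyl group should place the new hydroxyl cis to that group (1R).

Step 2
Reactants: 2 cis-carveol
Product: 3 trans-carveyl 4-nitrobenzoate [(1S,5R)-2-methyl-5-(prop-1-en-2-yl)cyclohex-2-en-1-yl 4-nitrobenzoate]
Conditions: 4-O2NC6H4CO2H, PPh3, DIAD, THF, 0 °C to rt
Reagents that add atoms: 4-nitrobenzoic acid O=C(O)c1ccc(cc1)[N+](=O)[O-]
Why: In the Mitsunobu reaction the acidic carboxylate displaces the alkoxyphosphonium group by SN2, which inverts the carbinol carbon to S, the configuration that C3 keeps to the end.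

Step 3
Reactants: 3 trans-carveyl 4-nitrobenzoate
Product: 4 trans-carveol [(1S,5R)-2-methyl-5-(prop-1-en-2-yl)cyclohex-2-en-1-ol]
Conditions: K2CO3, MeOH, rt
Reagents that add atoms: none
Why: Base-catalysed transesterification cleaves the acyl–oxygen bond of the activated ester, so the S carbinol centre is not touched.

Step 4
Reactants: 4 trans-carveol
Product: 5 trans-carveol TBS ether [tert-butyl(dimethyl){[(1S,5R)-2-methyl-5-(prop-1-en-2-yl)cyclohex-2-en-1-yl]oxy}silane]
Conditions: TBSCl, imidazole, DMF, rt
Reagents that add atoms: tert-butyldimethylsilyl chloride CC(C)(C)[Si](C)(C)Cl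
Why: Imidazole-promoted silylation gives a protecting group that withstands organolithium, KH, aluminium hydride, amide base, DDQ, peracid and SeO2 and is removed by fluoride at the end.

Step 5
Reactants: 5 trans-carveol TBS ether
Product: 6 (4S,6R)-4-(tert-butyldimethylsilyloxy)-3-methyl-6-(prop-1-en-2-yl)cyclohex-2-en-1-one
Conditions: CrO3, 3,5-dimethylpyrazole, CH2Cl2, −20 °C
Reagents that add atoms: chromium trioxide O=[Cr](=O)=O
Why: Allylic oxidation with the CrO3–3,5-dimethylpyrazole complex should convert the only allylic ring CH2 (future C6) into the enone carbonyl, because the other allylic ring C–H is shielded by the silyloxy group and the 1,1-disubstituted isopropenyl olefin is less reactive, while the cold non-basic medium leaves the C1 stereocentre and the unconjugated isopropenyl group in place.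

Step 6
Reactants: 7 cis-2-butene-1,4-diol; 8 4-methoxybenzaldehyde dimethyl acetal
Product: 9 2-(4-methoxyphenyl)-4,7-dihydro-1,3-dioxepine
Conditions: PPTS (cat.), CH2Cl2, 4 Å sieves, rt
Reagents that add atoms: none
Why: Acid-catalysed transacetalisation closes the seven-membered acetal readily because the cis olefin holds the two hydroxyl groups together and removal of methanol drives the equilibrium.

Step 7
Reactants: 9 2-(4-methoxyphenyl)-4,7-dihydro-1,3-dioxepine
Product: 10 2-(4-methoxyphenyl)-4,5-dihydro-1,3-dioxepine (racemic)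
Conditions: RuHCl(CO)(PPh3)3 (cat.), toluene, 110 °C
Reagents that add atoms: none
Why: Ruthenium hydride catalysed olefin isomerisation (hydrometalation then β-hydride elimination) moves the double bond by one position into conjugation with oxygen, where the enol ether is the thermodynamic sink, and the acetal carbon thereby becomes a stereocentre that is formed racemic.

Step 8
Reactants: 10 2-(4-methoxyphenyl)-4,5-dihydro-1,3-dioxepine
Product: 12 6-bromo-2-(4-methoxyphenyl)-4,5-dihydro-1,3-dioxepine, via dibromide 11 (not isolated)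
Conditions: Br2, CH2Cl2, −78 °C; then Et3N, −78 °C to rt
Reagents that add atoms: bromine BrBr
Why: This is the standard bromination–dehydrobromination route to cyclic β-bromo enol ethers, in which the enol ether outruns the anisyl ring at −78 °C and the amine then removes the labile bromide next to oxygen together with the adjacent C–H.

Step 9
Reactants: 12 6-bromo-2-(4-methoxyphenyl)-4,5-dihydro-1,3-dioxepine; 6 (4S,6R)-4-(tert-butyldimethylsilyloxy)-3-methyl-6-(prop-1-en-2-yl)cyclohex-2-en-1-one
Product: 15 (1R,4S,6R)-4-(tert-butyldimethylsilyloxy)-1-[2-(4-methoxyphenyl)-4,5-dihydro-1,3-dioxepin-6-yl]-3-methyl-6-(prop-1-en-2-yl)cyclohex-2-en-1-ol, via vinyllithium 13 (not isolated), via organocerium reagent 14 (not isolated)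
Conditions: 12, t-BuLi (2 equiv), Et2O, −95 °C; CeCl3, THF, −78 °C; then 6, −78 °C; aq NH4Cl
Reagents that add atoms: none
Why: Bromine–lithium exchange followed by organocerium 1,2-addition is standard for cyclic β-bromo enol ethers and enolisable enones: the weakly basic cerium reagent spares the acidic C1–H, attack anti to the neighbouring isopropenyl group should give the carbinol with the two alkenyl groups trans (a centre that step 10 erases), and, since the metal stands anti to O8 across the double bond so that ring-opening β-elimination to an alkyne is possible, the reagent is generated below −90 °C and consumed without delay.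

Step 10
Reactants: 15 (1R,4S,6R)-4-(tert-butyldimethylsilyloxy)-1-[2-(4-methoxyphenyl)-4,5-dihydro-1,3-dioxepin-6-yl]-3-methyl-6-(prop-1-en-2-yl)cyclohex-2-en-1-ol
Product: 18 (3S,7R,8R)-3-(tert-butyldimethylsilyloxy)-8,12-[(4-methoxybenzylidene)bis(oxy)]-13-norgermacra-1(10)E,4Z-dien-6-one (cis-fused dioxepane), via potassium alkoxide 16 (not isolated), via potassium enolate 17 (not isolated)
Conditions: KH, 18-crown-6, THF, 0 °C to rt; then cannulated into AcOH–THF, −78 °C
Reagents that add atoms: none
Why: Proposed new method: KH/18-crown-6 converts 15 into the naked alkoxide 16, whose oxyanion weakens the C1–C6 bond so that the 1,5-diene C8=C7–C6–C1–C10=C9 undergoes a concerted [3,3] shift that forms C8–C9 and releases enolate 17; the closest known reaction type is the anionic oxy-Cope ring expansion of 1-alkenyl-6-isopropenylcyclohex-2-en-1-ols to (E,Z)-cyclodecadienones, and the untested element is the oxygen-bearing enol ether terminus, which makes 17 a β-alkoxy enolate. The ten-membered ring is closed by a four-atom ring expansion of the cyclohexene rather than by end-to-end cyclisation, and the dihydrodioxepine is simply carried over into a cis-fused dioxepane. C8 is set by chirality transfer from the carvone-derived centre C1 through a chair in which C2 and C5 are equatorial and O8, which the seven-membered ring holds cis to C11 and trans to C6, is equatorial too, which translates R at C1 into 8R. C7 is set on quenching, because the ring-trans enolate cannot swing its tethered C11 through the ring and therefore offers only its outer face to the proton (7R, H7 anti to the new C8–C9 bond). The step needs chair over boat, E geometry at C1=C10 and survival of the C8–O8 bond: the trans-diequatorial alkenyl groups installed in step 9 secure the first two, and the third rests on the fact that C8–C9 lies parallel to the enolate π orbitals while the tether keeps C8–O8 close to the nodal plane, so E1cB loss of O8 should stay slow until the cold acidic quench. Because the donor oxygen may retard the shift, the temperature is raised only as far as conversion demands and crude 18 is reduced at once.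

Step 11
Reactants: 18 (3S,7R,8R)-3-(tert-butyldimethylsilyloxy)-8,12-[(4-methoxybenzylidene)bis(oxy)]-13-norgermacra-1(10)E,4Z-dien-6-one
Product: 20 (3S,6R,7S,8R)-3-(tert-butyldimethylsilyloxy)-8-(4-methoxybenzyloxy)-13-norgermacra-1(10)E,4Z-diene-6,12-diol, via aluminium alkoxide 19 (not isolated)
Conditions: i-Bu2AlH (excess), CH2Cl2, −78 °C, then 0 °C; aq KNaC4H4O6 work-up
Reagents that add atoms: none
Why: 1,2-Reduction of the enone by i-Bu2AlH on the outer face of the carbonyl (the face that also carries H7) should set 6R, and on warming the same reagent performs the known reductive opening of a 4-methoxybenzylidene acetal by binding the less hindered primary O12, so that the PMB group stays on O8 and the acetal stereocentre disappears.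

Step 12
Reactants: 20 (3S,6R,7S,8R)-3-(tert-butyldimethylsilyloxy)-8-(4-methoxybenzyloxy)-13-norgermacra-1(10)E,4Z-diene-6,12-diol
Product: 22 (3S,6R,7R,8R)-3-(tert-butyldimethylsilyloxy)-8-(4-methoxybenzyloxy)-13-norgermacra-1(10)E,4Z-dien-12,6-olide (trans-fused), via lactol 21 (not isolated)
Conditions: TEMPO (cat.), PhI(OAc)2, CH2Cl2, rt
Reagents that add atoms: none
Why: In this oxoammonium-mediated oxidative lactonisation of a 1,4-diol the primary alcohol is oxidised first, the aldehyde closes onto the C6 hydroxyl as a γ-lactol that is oxidised again, no stereocentre is touched, and the PMB group on O8 rules out the competing 8,12-lactone.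

Step 13
Reactants: 22 (3S,6R,7R,8R)-3-(tert-butyldimethylsilyloxy)-8-(4-methoxybenzyloxy)-13-norgermacra-1(10)E,4Z-dien-12,6-olide
Product: 24 13-(dimethylamino)-3-(tert-butyldimethylsilyloxy)-8-(4-methoxybenzyloxy)germacra-1(10)E,4Z-dien-12,6-olide (C11 configuration immaterial), via lithium enolate 23 (not isolated)
Conditions: LiN(i-Pr)2, THF, −78 °C; Me2N=CH2 I, −78 °C to rt
Reagents that add atoms: N,N-dimethylmethyleneiminium iodide (Eschenmoser's salt) C=[N+](C)C.[I-]
Why: Mannich-type aminomethylation of the lactone enolate brings in C13, the enolate is safe because C7 carries no leaving group, and the new C11 centre is erased in the next step.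

Step 14
Reactants: 24 13-(dimethylamino)-3-(tert-butyldimethylsilyloxy)-8-(4-methoxybenzyloxy)germacra-1(10)E,4Z-dien-12,6-olide
Product: 26 (3S,6R,7R,8R)-3-(tert-butyldimethylsilyloxy)-8-(4-methoxybenzyloxy)germacra-1(10)E,4Z,11(13)-trien-12,6-olide, via ammonium iodide 25 (not isolated)
Conditions: MeI, THF–MeOH, rt; then aq NaHCO3, CH2Cl2, rt
Reagents that add atoms: none
Why: Quaternisation followed by Hofmann-type (E1cB) elimination of trimethylamine is the standard mild way to an α-methylene-γ-lactone and needs only bicarbonate as base.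

Step 15
Reactants: 26 (3S,6R,7R,8R)-3-(tert-butyldimethylsilyloxy)-8-(4-methoxybenzyloxy)germacra-1(10)E,4Z,11(13)-trien-12,6-olide
Product: 27 (3S,6R,7R,8R)-3-(tert-butyldimethylsilyloxy)-8-hydroxygermacra-1(10)E,4Z,11(13)-trien-12,6-olide
Conditions: DDQ, CH2Cl2–pH 7 buffer, 0 °C
Reagents that add atoms: none
Why: Oxidative PMB cleavage with DDQ proceeds by hydride abstraction from the electron-rich benzylic position and hydrolysis, conditions under which the silyl ether, the lactone and the isolated olefins should persist.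

Step 16
Reactants: 27 (3S,6R,7R,8R)-3-(tert-butyldimethylsilyloxy)-8-hydroxygermacra-1(10)E,4Z,11(13)-trien-12,6-olide; 28 methacrylic anhydride
Product: 29 (3S,6R,7R,8R)-3-(tert-butyldimethylsilyloxy)-8-(methacryloyloxy)germacra-1(10)E,4Z,11(13)-trien-12,6-olide
Conditions: DMAP, Et3N, CH2Cl2, 0 °C to rt
Reagents that add atoms: none
Why: DMAP-catalysed acyl transfer esterifies the hindered C8 hydroxyl with retention, and the aprotic medium gives no opportunity for translactonisation onto O8.

Step 17
Reactants: 29 (3S,6R,7R,8R)-3-(tert-butyldimethylsilyloxy)-8-(methacryloyloxy)germacra-1(10)E,4Z,11(13)-trien-12,6-olide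
Product: 30 (1R,3S,6R,7R,8R,10R)-1,10-epoxy-3-(tert-butyldimethylsilyloxy)-8-(methacryloyloxy)germacra-4Z,11(13)-dien-12,6-olide (1β,10α-epoxide)
Conditions: mCPBA, NaHCO3, CH2Cl2, −20 to 0 °C
Reagents that add atoms: 3-chloroperbenzoic acid O=C(OO)c1cccc(Cl)c1
Why: The Prilezhaev epoxidation should pick the only electron-rich and strained olefin (C4=C5 is flanked by two allylic C–O bonds and the other two are conjugated with carbonyl groups), the E geometry is transferred stereospecifically into the trans-epoxide, and peripheral attack on the lactone-locked conformer that holds C14 on the β face should give 1R,10R.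

Step 18
Reactants: 30 (1R,3S,6R,7R,8R,10R)-1,10-epoxy-3-(tert-butyldimethylsilyloxy)-8-(methacryloyloxy)germacra-4Z,11(13)-dien-12,6-olide
Product: 31 15-hydroxy derivative of 30 (4Z, ring-cis geometry kept)
Conditions: SeO2 (0.5 equiv), t-BuOOH, CH2Cl2, rt to 35 °C
Reagents that add atoms: selenium dioxide O=[Se]=O; tert-butyl hydroperoxide CC(C)(C)OO
Why: Riley-type allylic oxidation (ene reaction then [2,3]-sigmatropic shift) goes to the more substituted end of the last unactivated olefin and there to the methyl group trans to C6, the [2,3] step returns the double bond to C4=C5 with the same ring-cis geometry, and epoxides and α-methylene lactones are known to tolerate this reagent pair.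

Step 19
Reactants: 31 15-hydroxy derivative of 30
Product: 32 15-oxo derivative of 30 (3-O-TBS ether of the target)
Conditions: MnO2, CH2Cl2, rt
Reagents that add atoms: none
Why: Neutral MnO2 oxidation is selective for the primary allylic alcohol and also converges any aldehyde already formed in step 18 to a single product.

Step 20
Reactants: 32 15-oxo derivative of 30
Product: 33 target CNP0534814.1 [(1R,3S,6R,7R,8R,10R)-1,10-epoxy-3-hydroxy-8-(methacryloyloxy)-15-oxogermacra-4,11(13)-dien-12,6-olide with ring-cis C4=C5]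
Conditions: HF·pyridine, pyridine, THF, 0 °C to rt
Reagents that add atoms: none
Why: Fluoride-induced desilylation in a pyridine-buffered medium frees the C3 hydroxyl while avoiding both the acid that would trigger transannular opening of the epoxide and the base that would endanger the enal, the esters and the lactone.

Compound list
1 | (R)-(−)-carvone | CC1=CC[C@H](CC1=O)C(C)=C | starting material
2 | cis-carveol (1R,5R) | CC1=CC[C@H](C[C@H]1O)C(C)=C | intermediate
3 | trans-carveyl 4-nitrobenzoate (1S,5R) | CC1=CC[C@H](C[C@@H]1OC(=O)c2ccc(cc2)[N+](=O)[O-])C(C)=C | intermediate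
4 | trans-carveol (1S,5R) | CC1=CC[C@H](C[C@@H]1O)C(C)=C | intermediate
5 | trans-carveol TBS ether | CC1=CC[C@H](C[C@@H]1O[Si](C)(C)C(C)(C)C)C(C)=C | intermediate
6 | (4S,6R)-4-(tert-butyldimethylsilyloxy)-3-methyl-6-(prop-1-en-2-yl)cyclohex-2-en-1-one | CC1=CC(=O)[C@H](C[C@@H]1O[Si](C)(C)C(C)(C)C)C(C)=C | intermediate
7 | cis-2-butene-1,4-diol | OC/C=C\CO | starting material
8 | 4-methoxybenzaldehyde dimethyl acetal | COc1ccc(cc1)C(OC)OC | starting material
9 | 2-(4-methoxyphenyl)-4,7-dihydro-1,3-dioxepine | COc1ccc(cc1)C1OCC=CCO1 | intermediate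
10 | 2-(4-methoxyphenyl)-4,5-dihydro-1,3-dioxepine (racemic) | COc1ccc(cc1)C1OCCC=CO1 | intermediate
11 | 4,5-dibromo-2-(4-methoxyphenyl)-1,3-dioxepane (diastereomer mixture, not isolated) | COc1ccc(cc1)C1OCCC(Br)C(Br)O1 | intermediate
12 | 6-bromo-2-(4-methoxyphenyl)-4,5-dihydro-1,3-dioxepine (racemic) | COc1ccc(cc1)C1OCCC(Br)=CO1 | intermediate
13 | [2-(4-methoxyphenyl)-4,5-dihydro-1,3-dioxepin-6-yl]lithium (not isolated) | COc1ccc(cc1)C1OCCC([Li])=CO1 | intermediate
14 | dichloro[2-(4-methoxyphenyl)-4,5-dihydro-1,3-dioxepin-6-yl]cerium (not isolated) | COc1ccc(cc1)C1OCCC([Ce](Cl)Cl)=CO1 | intermediate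
15 | (1R,4S,6R)-dialkenyl carbinol, both acetal epimers | CC1=C[C@](O)(C2=COC(c3ccc(OC)cc3)OCC2)[C@H](C[C@@H]1O[Si](C)(C)C(C)(C)C)C(C)=C | intermediate
16 | potassium alkoxide of 15 (not isolated) | CC1=C[C@]([O-])(C2=COC(c3ccc(OC)cc3)OCC2)[C@H](C[C@@H]1O[Si](C)(C)C(C)(C)C)C(C)=C.[K+] | intermediate
17 | ring-trans potassium C6=C7 enolate, 8R (not isolated) | COc1ccc(cc1)C2OCC/C3=C([O-])\C=C(C)/[C@@H](O[Si](C)(C)C(C)(C)C)C/C=C(C)/C[C@H]3O2.[K+] | intermediate
18 | (3S,7R,8R)-13-norgermacra-1(10)E,4Z-dien-6-one with cis-fused O8–O12 4-methoxybenzylidene acetal | COc1ccc(cc1)C2OCC[C@@H]3[C@H](O2)C/C(C)=C/C[C@H](O[Si](C)(C)C(C)(C)C)/C(C)=C\C3=O | intermediate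
19 | diisobutylaluminium 6-alkoxide of the reduced acetal (not isolated) | COc1ccc(cc1)C2OCC[C@@H]3[C@H](O2)C/C(C)=C/C[C@H](O[Si](C)(C)C(C)(C)C)/C(C)=C\[C@H]3O[Al](CC(C)C)CC(C)C | intermediate
20 | (3S,6R,7S,8R)-6,12-diol with O8 PMB ether | OCC[C@@H]1[C@H](OCc2ccc(OC)cc2)C/C(C)=C/C[C@H](O[Si](C)(C)C(C)(C)C)/C(C)=C\[C@H]1O | intermediate
21 | 6,12-lactol (C12 epimers, not isolated) | OC1C[C@@H]2[C@H](OCc3ccc(OC)cc3)C/C(C)=C/C[C@H](O[Si](C)(C)C(C)(C)C)/C(C)=C\[C@H]2O1 | intermediate
22 | (3S,6R,7R,8R) trans-fused 12,6-lactone, O8 PMB ether | O=C1C[C@@H]2[C@H](OCc3ccc(OC)cc3)C/C(C)=C/C[C@H](O[Si](C)(C)C(C)(C)C)/C(C)=C\[C@H]2O1 | intermediate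
23 | lithium enolate of 22 (not isolated) | [Li+].[O-]C1=C[C@@H]2[C@H](OCc3ccc(OC)cc3)C/C(C)=C/C[C@H](O[Si](C)(C)C(C)(C)C)/C(C)=C\[C@H]2O1 | intermediate
24 | 11-(dimethylaminomethyl) lactone (C11 undefined) | O=C1C(CN(C)C)[C@@H]2[C@H](OCc3ccc(OC)cc3)C/C(C)=C/C[C@H](O[Si](C)(C)C(C)(C)C)/C(C)=C\[C@H]2O1 | intermediate
25 | trimethylammonium iodide of 24 (not isolated) | O=C1C(C[N+](C)(C)C)[C@@H]2[C@H](OCc3ccc(OC)cc3)C/C(C)=C/C[C@H](O[Si](C)(C)C(C)(C)C)/C(C)=C\[C@H]2O1.[I-] | intermediate
26 | α-methylene lactone, O8 PMB ether | O=C1C(=C)[C@@H]2[C@H](OCc3ccc(OC)cc3)C/C(C)=C/C[C@H](O[Si](C)(C)C(C)(C)C)/C(C)=C\[C@H]2O1 | intermediate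
27 | α-methylene lactone with free 8β-hydroxyl | O=C1C(=C)[C@@H]2[C@H](O)C/C(C)=C/C[C@H](O[Si](C)(C)C(C)(C)C)/C(C)=C\[C@H]2O1 | intermediate
28 | methacrylic anhydride | C=C(C)C(=O)OC(=O)C(C)=C | starting material
29 | 8β-methacrylate of the 1(10)E,4Z-diene | O=C1C(=C)[C@@H]2[C@H](OC(=O)C(C)=C)C/C(C)=C/C[C@H](O[Si](C)(C)C(C)(C)C)/C(C)=C\[C@H]2O1 | intermediate
30 | (1R,10R)-epoxide (1β,10α) | C=C(C)C(=O)O[C@@H]1C[C@@]2(C)O[C@@H]2C[C@H](O[Si](C)(C)C(C)(C)C)/C(C)=C\[C@H]2OC(=O)C(=C)[C@@H]21 | intermediate
31 | 15-hydroxy epoxide | C=C(C)C(=O)O[C@@H]1C[C@@]2(C)O[C@@H]2C[C@H](O[Si](C)(C)C(C)(C)C)/C(CO)=C\[C@H]2OC(=O)C(=C)[C@@H]21 | intermediate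
32 | 15-oxo epoxide, 3-O-TBS ether of the target | C=C(C)C(=O)O[C@@H]1C[C@@]2(C)O[C@@H]2C[C@H](O[Si](C)(C)C(C)(C)C)/C(C=O)=C\[C@H]2OC(=O)C(=C)[C@@H]21 | intermediate
33 | CNP0534814.1 | C=C(C)C(=O)O[C@@H]1C[C@@]2(C)O[C@@H]2C[C@H](O)/C(C=O)=C\[C@H]2OC(=O)C(=C)[C@@H]21 | target

Total step count: 20. Longest linear sequence: 17 steps (steps 1–5 and 9–20).

Steps most likely to fail

Step 10. After the shift the β-alkoxy enolate may expel O8 (E1cB, followed by collapse of the hemiacetal alkoxide). Alternatively, the donor-substituted terminus may slow the rearrangement so far that fragmentation or migration of the isopropenyl double bond takes over.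

- The fallback takes the oxygen off the migrating terminus, so that the ring expansion lies inside the known substrate class, and brings O8 in afterwards. It sets out from enone 6 and comes back at ketone 18.
- Commercial 3-bromobut-3-en-1-ol is silylated (Et3SiCl, imidazole) to (3-bromobut-3-en-1-yloxy)triethylsilane F1. This is lithiated (t-BuLi, −78 °C) and added to 6 in the presence of CeCl3 to give the oxygen-free dialkenyl carbinol F2.
- KH/18-crown-6 then effects the precedented anionic oxy-Cope expansion, and the enolate is trapped with Me3SiCl as the ring-trans trimethylsilyl enol ether F3.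
- Saegusa–Ito dehydrogenation (Pd(OAc)2, MeCN) should give the cross-conjugated 1(10),4,7-trien-6-one F4.
- Copper-catalysed conjugate borylation (CuCl, NaOt-Bu, a chiral BINAP-type bisphosphine, B2pin2, MeOH) should attack the less substituted β-carbon C8 from the open face, with protonation at C7 on the outer face. This gives the β-boryl ketone F5.
- NaBO3·4H2O oxidises F5 with retention to the 8β-hydroxy ketone F6. The sense of induction at C8 would have to be secured by the choice of ligand.
- PPTS in MeOH frees the primary alcohol to give the 8,12-diol ketone F7, and transacetalisation with 8 (PPTS, CH2Cl2) closes the dioxepane to 18.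

Step 18. The ene step may be too slow, because C4=C5 is deactivated by the allylic C3–O and C6–O bonds. Prolonged exposure would then lead to epoxide opening or unselective oxidation.

- The fallback replaces C–H oxidation with selenium by a stronger electrophile and an allylic transposition. It sets out from epoxide 30 and comes back at enal 32.
- Ene-type allylic chlorination with hypochlorous acid made in situ (NaOCl, CeCl3·7H2O, CH2Cl2–H2O, 0 °C) should put chlorine on C5 and move the double bond to C4=C15, giving the 5-chloro-4(15)-ene F8. Either C5 epimer serves.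
- NaI in DMSO with NaHCO3 then equilibrates the allylic halide to the primary C15 iodide, with the trisubstituted C4=C5 bond restored, and Kornblum oxidation converts it directly into 32.

Step 11. Hydride delivery may show poor or reversed facial selectivity if the C6 carbonyl swings to the other side of the ring before reduction.

- The fallback does not fight the ring bias but corrects C6 by substitution. It sets out from ketone 18 and comes back at lactone 22.
- The same i-Bu2AlH operation would give the 6-epi-diol F9, and TEMPO/PhI(OAc)2 would turn it into the cis-fused 6-epi-lactone F10.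
- LiOH (THF–H2O) followed by cold, careful acidification gives the 6-epi hydroxy acid F11.
- Mitsunobu lactonisation (PPh3, DIAD, THF, 0 °C) closes the ring by intramolecular SN2 displacement with inversion at C6, giving 22.

Further compounds
F1 | step 10 | (3-bromobut-3-en-1-yloxy)triethylsilane | C=C(Br)CCO[Si](CC)(CC)CC
F2 | step 10 | (1R,4S,6R)-4-(tert-butyldimethylsilyloxy)-3-methyl-6-(prop-1-en-2-yl)-1-[4-(triethylsilyloxy)but-1-en-2-yl]cyclohex-2-en-1-ol | CC1=C[C@](O)(C(=C)CCO[Si](CC)(CC)CC)[C@H](C[C@@H]1O[Si](C)(C)C(C)(C)C)C(C)=C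
F3 | step 10 | ring-trans C6=C7 trimethylsilyl enol ether of the 8-deoxy 13-norgermacra-1(10)E,4Z-dien-6-one | CC[Si](CC)(CC)OCC/C1=C(O[Si](C)(C)C)\C=C(C)/[C@@H](O[Si](C)(C)C(C)(C)C)C/C=C(C)/CC1
F4 | step 10 | (3S)-3-(tert-butyldimethylsilyloxy)-12-(triethylsilyloxy)-13-norgermacra-1(10)E,4Z,7Z-trien-6-one | CC[Si](CC)(CC)OCC/C1=C/C/C(C)=C/C[C@H](O[Si](C)(C)C(C)(C)C)/C(C)=C\C1=O
F5 | step 10 | 8β-(pinacolatoboryl) ketone | CC[Si](CC)(CC)OCC[C@@H]1[C@H](B2OC(C)(C)C(C)(C)O2)C/C(C)=C/C[C@H](O[Si](C)(C)C(C)(C)C)/C(C)=C\C1=O
F6 | step 10 | 8β-hydroxy-12-(triethylsilyloxy) ketone | CC[Si](CC)(CC)OCC[C@@H]1[C@H](O)C/C(C)=C/C[C@H](O[Si](C)(C)C(C)(C)C)/C(C)=C\C1=O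
F7 | step 10 | 8β,12-dihydroxy ketone | OCC[C@@H]1[C@H](O)C/C(C)=C/C[C@H](O[Si](C)(C)C(C)(C)C)/C(C)=C\C1=O
F8 | step 18 | 5-chloro-4(15)-ene derived from 30 (C5 undefined) | C=C(C)C(=O)O[C@@H]1C[C@@]2(C)O[C@@H]2C[C@H](O[Si](C)(C)C(C)(C)C)C(=C)C(Cl)[C@H]2OC(=O)C(=C)[C@@H]21
F9 | step 11 | 6-epi-diol (6-epimer of 20) | OCC[C@@H]1[C@H](OCc2ccc(OC)cc2)C/C(C)=C/C[C@H](O[Si](C)(C)C(C)(C)C)/C(C)=C\[C@@H]1O
F10 | step 11 | cis-fused 6-epi-lactone (6-epimer of 22) | O=C1C[C@@H]2[C@H](OCc3ccc(OC)cc3)C/C(C)=C/C[C@H](O[Si](C)(C)C(C)(C)C)/C(C)=C\[C@@H]2O1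
F11 | step 11 | 6-epi 6-hydroxy-12-oic acid | OC(=O)C[C@@H]1[C@H](OCc2ccc(OC)cc2)C/C(C)=C/C[C@H](O[Si](C)(C)C(C)(C)C)/C(C)=C\[C@@H]1O
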